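**Strategy**

The hydroperoxy-dienone ring is read as a para-alkylphenol oxygenated at the ring-fusion carbon para to oxygen (C-4a, 1,4 to the C-7 carbonyl; naphthalene locants), so the last step is a substrate-controlled singlet-oxygen dearomatisation. The phenol ring is built by a formal [3+3] benzannulation: a cyclohexylidenemethyl boronate (C-8, C-8a, C-4a) and 3,3-dichloro-2-methylacryloyl chloride (C-7, C-6, C-5) are joined in one pot by acyl Suzuki coupling (C-8 to C-7) and by γ-deprotonation, 6π closure and loss of HCl (C-4a to C-5). This exploits that C-4a is the only γ-CH2 of the cyclohexylidene enone, C-1 being quaternary. The isopropenyl centre comes from catalysis, the other two from relay.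

Key step: step 7

Remark: locants are the naphthalene locants of the target and are kept for the tetralin intermediates. C-1 is the quaternary carbon, C-2 the isopropenyl-bearing CH, C-4a the hydroperoxy-bearing carbon, C-5 vinyl-bearing, C-6 methyl-bearing, C-7 the carbonyl, C-8 the ring CH and C-8a the sp2 ring-fusion carbon.

**Route**

Step 1
Reactants: 1 2-methylcyclohex-2-en-1-one; 2 prop-1-en-2-ylmagnesium bromide (isopropenylmagnesium bromide)
Product: 4 (3S)-2-methyl-3-(prop-1-en-2-yl)cyclohexan-1-one (both C-2 epimers), via magnesium enolate 3 (not isolated)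
Conditions: 2 (1.2 equiv, slow addition), Cu(OTf)2 (3 mol %), chiral hydroxyalkyl-imidazolinium salt as NHC precursor (4 mol %), Et2O, −30 °C; then sat. aq. NH4Cl
Reagents that add atoms: none
Why: Copper-catalysed asymmetric conjugate addition of an alkenyl Grignard reagent to an α-substituted cyclic enone; the chiral NHC–copper complex selects the enone face so that C-3 is formed S (the future C-2 of the target), and protonation of enolate 3 leaves C-2 of 4 as an inconsequential epimer mixture.

Step 2
Reactants: 4 (3S)-2-methyl-3-(prop-1-en-2-yl)cyclohexan-1-one; 5 methyl acrylate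
Product: 6 methyl 3-[(1R,6R)-1-methyl-2-oxo-6-(prop-1-en-2-yl)cyclohexyl]propanoate
Conditions: 5 (1.2 equiv), t-BuOK (0.1 equiv), t-BuOH–THF, 0 °C
Reagents that add atoms: none
Why: Base-catalysed Michael addition through the more substituted enolate, as in Robinson annulations of 2,3-dialkylcyclohexanones; the acrylate should approach anti to the adjacent isopropenyl group (held pseudo-axial by allylic strain), so the quaternary centre forms with methyl cis and the propanoate arm trans to isopropenyl, and both C-2 epimers of 4 converge.

Step 3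
Reactants: 6 methyl 3-[(1R,6R)-1-methyl-2-oxo-6-(prop-1-en-2-yl)cyclohexyl]propanoate; 7 2,2'-methylenebis(4,4,5,5-tetramethyl-1,3,2-dioxaborolane)
Product: 8 methyl 3-[(1R,6R)-1-methyl-6-(prop-1-en-2-yl)-2-[(4,4,5,5-tetramethyl-1,3,2-dioxaborolan-2-yl)methylidene]cyclohexyl]propanoate (E/Z mixture)
Conditions: 7 (1.3 equiv), lithium 2,2,6,6-tetramethylpiperidide (1.25 equiv), THF, 0 °C; then 6, −78 °C to rt
Reagents that add atoms: none
Why: Boron–Wittig olefination; the lithiated gem-diboronate should add to the ketone, which is far more electrophilic than the methyl ester, and syn B–O elimination gives the alkenyl boronate, whose E/Z ratio is irrelevant because both isomers converge in step 7.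

Step 4
Reactants: 9 methyl pyruvate
Product: 10 methyl 3,3-dichloro-2-methylprop-2-enoate
Conditions: PPh3 (2.2 equiv), CCl4 (excess), MeCN, 0 to 60 °C
Reagents that add atoms: carbon tetrachloride, ClC(Cl)(Cl)Cl
Why: Wittig-type dichloromethylenation; Ph3P=CCl2 generated from PPh3 and CCl4 olefinates the activated ketone carbonyl of the α-keto ester and leaves the ester carbonyl alone.

Step 5
Reactants: 10 methyl 3,3-dichloro-2-methylprop-2-enoate
Product: 11 3,3-dichloro-2-methylprop-2-enoic acid
Conditions: LiOH·H2O (1.5 equiv), THF–H2O, 0 °C; then 1 M HCl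
Reagents that add atoms: lithium hydroxide, [Li+].[OH-]
Why: Saponification at 0 °C should be faster than conjugate addition–elimination at the hindered, α-substituted dichlorovinyl carbon.

Step 6
Reactants: 11 3,3-dichloro-2-methylprop-2-enoic acid
Product: 12 3,3-dichloro-2-methylprop-2-enoyl chloride
Conditions: (COCl)2 (1.3 equiv), DMF (cat.), CH2Cl2, 0 °C to rt; evaporation, used crude
Reagents that add atoms: oxalyl chloride, ClC(=O)C(=O)Cl
Why: DMF-catalysed (Vilsmeier-type) conversion of the acid into the acid chloride, with only gaseous by-products.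

Step 7
Reactants: 8 alkenyl boronate (E/Z mixture); 12 3,3-dichloro-2-methylprop-2-enoyl chloride
Product: 14 methyl 3-[(1R,2R)-5-chloro-7-hydroxy-1,6-dimethyl-2-(prop-1-en-2-yl)-1,2,3,4-tetrahydronaphthalen-1-yl]propanoate, via dienone 13 (not isolated)
Conditions: 12 (1.05 equiv), Pd(PPh3)4 (5 mol %), Cs2CO3 (4 equiv), toluene–DMF (4:1, 0.02 M), 60 to 100 °C, one pot; aq. NH4Cl work-up
Reagents that add atoms: none
Why: Proposed new method: zerovalent palladium inserts into the acyl C–Cl bond of 12, transmetalation from 8 and reductive elimination join the exocyclic CH to the carbonyl carbon (dienone 13), and carbonate then removes a γ-hydrogen to give a 2-oxido-hexatriene that closes onto the dichloromethylene carbon, expels chloride (E1cB) and tautomerises to the phenoxide. The closest known reaction types are the acylative Suzuki–Miyaura coupling of acid chlorides, the 6π benzannulation of 2-siloxy-trienes and dienylketenes, and the addition–elimination annulation of allyl anions with α-oxo ketene dithioacetals; their union in one pot on a γ-enolisable β,β-dichlorodivinyl ketone is what is new. The one ring formed, the future phenol ring, closes by thermal disrotatory 6π-electrocyclisation of the trienolate, in polar terms a 6-endo-trig vinylogous addition–elimination. No stereocentre is created, since the transient sp3 ring-fusion CH is lost on aromatisation, and both alkene isomers of 8 give the same equilibrating trienolate, so the step is stereoconvergent and leaves C-1 and C-2 untouched. It needs acyl over vinylic C–Cl insertion, which the far faster oxidative addition of the acid chloride should secure, and a single site of deprotonation, secured because only C-4a carries γ-hydrogens (C-1 is quaternary, the dichlorovinyl arm has none); high dilution and the irreversible chloride loss favour ring closure over intermolecular addition.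

Step 8
Reactants: 14 chlorophenol; 15 tributyl(ethenyl)stannane
Product: 16 methyl 3-[(1R,2R)-5-ethenyl-7-hydroxy-1,6-dimethyl-2-(prop-1-en-2-yl)-1,2,3,4-tetrahydronaphthalen-1-yl]propanoate
Conditions: 15 (1.3 equiv), Pd(P(t-Bu)3)2 (5 mol %), CsF (2.2 equiv), 1,4-dioxane, 100 °C
Reagents that add atoms: none
Why: Stille cross-coupling; the bulky, electron-rich zerovalent palladium catalyst with fluoride activation of the stannane is suited to di-ortho-substituted aryl chlorides and should tolerate the ester, the free phenol and the alkenes.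

Step 9
Reactants: 16 vinyl phenol
Product: 17 trigonochinene C, methyl 3-[(1R,2R,4aR)-5-ethenyl-4a-hydroperoxy-1,6-dimethyl-7-oxo-2-(prop-1-en-2-yl)-1,2,3,4,4a,7-hexahydronaphthalen-1-yl]propanoate
Conditions: O2 (1 atm), meso-tetraphenylporphyrin (1 mol %), white LED, CH2Cl2–MeOH (4:1), −20 °C, stopped at full consumption of 16
Reagents that add atoms: dioxygen, O=O
Why: Sensitised singlet-oxygen oxygenation of a para-alkylphenol (formal [4+2] addition across C-7/C-4a and opening to the 4-hydroperoxy-2,5-dienone), the electron-rich phenol reacting far faster than the 1,1-disubstituted or styrenyl alkenes; the C-4a centre is set by substrate control, oxygen bonding axially to the half-chair of the cyclohexane ring that keeps isopropenyl equatorial, i.e. anti to the pseudo-axial C-4 hydrogen, syn to the axial C-1 methyl and anti to the propanoate arm, which leads directly to the chair of the 4aR product.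

**Compound list**

1 | 2-methylcyclohex-2-en-1-one | CC1=CCCCC1=O | starting material
2 | prop-1-en-2-ylmagnesium bromide | CC(=C)[Mg]Br | starting material
3 | bromomagnesium (R)-2-methyl-3-(prop-1-en-2-yl)cyclohex-1-en-1-olate | CC1=C(O[Mg]Br)CCC[C@@H]1C(C)=C | intermediate
4 | (3S)-2-methyl-3-(prop-1-en-2-yl)cyclohexan-1-one (C-2 epimers) | O=C1CCC[C@H](C(C)=C)C1C | intermediate
5 | methyl acrylate | C=CC(=O)OC | starting material
6 | methyl 3-[(1R,6R)-1-methyl-2-oxo-6-(prop-1-en-2-yl)cyclohexyl]propanoate | O=C1CCC[C@H](C(C)=C)[C@@]1(C)CCC(=O)OC | intermediate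
7 | 2,2'-methylenebis(4,4,5,5-tetramethyl-1,3,2-dioxaborolane) | CC1(C)OB(CB2OC(C)(C)C(C)(C)O2)OC1(C)C | starting material
8 | methyl 3-[(1R,6R)-1-methyl-6-(prop-1-en-2-yl)-2-[(4,4,5,5-tetramethyl-1,3,2-dioxaborolan-2-yl)methylidene]cyclohexyl]propanoate (E/Z) | CC1(C)OB(C=C2CCC[C@H](C(C)=C)[C@@]2(C)CCC(=O)OC)OC1(C)C | intermediate
9 | methyl pyruvate | CC(=O)C(=O)OC | starting material
10 | methyl 3,3-dichloro-2-methylprop-2-enoate | COC(=O)C(C)=C(Cl)Cl | intermediate
11 | 3,3-dichloro-2-methylprop-2-enoic acid | OC(=O)C(C)=C(Cl)Cl | intermediate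
12 | 3,3-dichloro-2-methylprop-2-enoyl chloride | ClC(=O)C(C)=C(Cl)Cl | intermediate
13 | methyl 3-[(1R,6R)-2-(4,4-dichloro-3-methyl-2-oxobut-3-en-1-ylidene)-1-methyl-6-(prop-1-en-2-yl)cyclohexyl]propanoate (E/Z) | ClC(Cl)=C(C)C(=O)C=C1CCC[C@H](C(C)=C)[C@@]1(C)CCC(=O)OC | intermediate
14 | methyl 3-[(1R,2R)-5-chloro-7-hydroxy-1,6-dimethyl-2-(prop-1-en-2-yl)-1,2,3,4-tetrahydronaphthalen-1-yl]propanoate | Clc1c(C)c(O)cc2c1CC[C@H](C(C)=C)[C@@]2(C)CCC(=O)OC | intermediate
15 | tributyl(ethenyl)stannane | C=C[Sn](CCCC)(CCCC)CCCC | starting material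
16 | methyl 3-[(1R,2R)-5-ethenyl-7-hydroxy-1,6-dimethyl-2-(prop-1-en-2-yl)-1,2,3,4-tetrahydronaphthalen-1-yl]propanoate | C=Cc1c(C)c(O)cc2c1CC[C@H](C(C)=C)[C@@]2(C)CCC(=O)OC | intermediate
17 | trigonochinene C, methyl 3-[(1R,2R,4aR)-5-ethenyl-4a-hydroperoxy-1,6-dimethyl-7-oxo-2-(prop-1-en-2-yl)-1,2,3,4,4a,7-hexahydronaphthalen-1-yl]propanoate | C=CC1=C(C)C(=O)C=C2[C@]1(OO)CC[C@H](C(=C)C)[C@@]2(C)CCC(=O)OC | target

**Step count and risks**

Total: 9 steps. Longest linear sequence: 6 steps (1, 2, 3, 7, 8, 9; the acid chloride branch 4, 5, 6, 7, 8, 9 is equally long).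

Most likely to fail, in this order:

Step 7 (proposed new method). The dienone may be diverted before ring closure, by palladium insertion into its activated vinylic C–Cl bonds or by intermolecular conjugate addition, while γ-deprotonation by carbonate is slow. The fallback is stepwise, neutral and uses known chemistry. It sets out from 8 and 12: the acylative Suzuki–Miyaura coupling is run alone (Pd(PPh3)4, anhydrous K3PO4, toluene, 60 °C) and dienone 13 is isolated. Soft enolisation with TBSOTf and Et3N at the only γ-position should give the silyl trienol ether F1. Heating in toluene at 110 °C with 2,6-lutidine and a trace of iodine (enol ether E/Z equilibration) should effect thermal 6π-electrocyclisation and loss of HCl to the aryl silyl ether F2. Bu4NF in THF removes the silyl group and the route is rejoined at 14.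

Step 9. Facial selectivity of oxygen delivery to C-4a may be poor if the ring-flipped half-chair (axial isopropenyl) competes, and the isopropenyl group may be over-oxidised at high conversion. The fallback replaces reliance on kinetic control by separation and recycling. It sets out from 16: the oxygenation is stopped at partial conversion and 17 is separated by chromatography from its C-4a epimer, the (4aS)-hydroperoxide F3. F3 is reduced with PPh3 to the (4aS)-para-quinol F4 and then with zinc dust in acetic acid, which rearomatises it, so the material comes back to the route at 16 and is resubmitted.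

Step 3. The basic α-boryl carbanion may enolise the hindered α-quaternary ketone, or attack the ester, in place of carbonyl addition. The fallback sets out from 6: Wittig chloromethylenation ((chloromethyl)triphenylphosphonium chloride, NaN(SiMe3)2, THF, 0 °C to rt) should give the alkenyl chloride F5 (E/Z). Miyaura borylation (B2pin2, Pd2(dba)3, XPhos, KOAc, 1,4-dioxane, 100 °C) returns to the route at 8.

**Further compounds**

F1 | step 7 | methyl 3-[(1R,6R)-2-[2-(tert-butyldimethylsilyloxy)-4,4-dichloro-3-methylbuta-1,3-dien-1-yl]-1-methyl-6-(prop-1-en-2-yl)cyclohex-2-en-1-yl]propanoate | ClC(Cl)=C(C)C(O[Si](C)(C)C(C)(C)C)=CC1=CCC[C@H](C(C)=C)[C@@]1(C)CCC(=O)OC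
F2 | step 7 | methyl 3-[(1R,2R)-7-(tert-butyldimethylsilyloxy)-5-chloro-1,6-dimethyl-2-(prop-1-en-2-yl)-1,2,3,4-tetrahydronaphthalen-1-yl]propanoate | Clc1c(C)c(O[Si](C)(C)C(C)(C)C)cc2c1CC[C@H](C(C)=C)[C@@]2(C)CCC(=O)OC
F3 | step 9 | methyl 3-[(1R,2R,4aS)-5-ethenyl-4a-hydroperoxy-1,6-dimethyl-7-oxo-2-(prop-1-en-2-yl)-1,2,3,4,4a,7-hexahydronaphthalen-1-yl]propanoate | C=CC1=C(C)C(=O)C=C2[C@@]1(OO)CC[C@H](C(=C)C)[C@@]2(C)CCC(=O)OC
F4 | step 9 | methyl 3-[(1R,2R,4aS)-5-ethenyl-4a-hydroxy-1,6-dimethyl-7-oxo-2-(prop-1-en-2-yl)-1,2,3,4,4a,7-hexahydronaphthalen-1-yl]propanoate | C=CC1=C(C)C(=O)C=C2[C@@]1(O)CC[C@H](C(=C)C)[C@@]2(C)CCC(=O)OC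
F5 | step 3 | methyl 3-[(1R,6R)-2-(chloromethylidene)-1-methyl-6-(prop-1-en-2-yl)cyclohexyl]propanoate (E/Z) | ClC=C1CCC[C@H](C(C)=C)[C@@]1(C)CCC(=O)OC
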